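**Retrosynthetic overview**
1. Feature: the benzene ring Ar1–Ar6 is a phloroglucinol with oxygen on Ar1, Ar3 and Ar5, one-carbon carbonyls on Ar2 and Ar4, and Ar6 bonded to benzylic C1′ on quaternary C4. Ar5–Ar6–Ar1 is therefore a malonyl unit, and Ar2–Ar3–Ar4 with both formyl carbons is a 3-oxoglutarate unit.
2. Late disconnections: CHO ⇐ CO2Me; C3H2 ⇐ C3=O; O–C1 of the oxepane ⇐ oxa-Michael addition of an ortho phenol to the C1=C2–C3=O enone.
3. Key disconnection: Ar1–Ar2 and Ar5–Ar4 ⇐ terpenoid malonyl dichloride + dimethyl 3-oxopentanedioate (double C-acylation).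
4. Early disconnections: C4–C1′ ⇐ Michael addition of the C4 dienolate to a benzylidenemalonate; C1=C2 ⇐ aldol; C5–C4 ⇐ nitroalkene Michael/Nef; C1=C10 ⇐ McMurry coupling on the ozonolysis product of (+)-2-carene.
5. Ring order: cyclopropane (chiral pool) → cycloheptane → cyclopentenone → benzene ring → oxepane.

Key step: step 14

Remark (numbering): aromadendrane numbering is used (C1–C15, benzylic C1′, Ar1–Ar6). β is the face that carries C11, H5, C14, C1′ and the ether oxygen; H6, H7, H10 and C15 are α.
Remark (assumption): compounds 1, 12, 20, 21 and 27 are taken as purchasable. C4 in 15–19 and C3 in 32–35 are carried as epimer mixtures, because C4 is reset in step 11 and C3 is erased in step 18.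

**Step 1**
Reactants: 1 (+)-2-carene
Product: 3 cis-2,2-dimethyl-3-(3-oxobutyl)cyclopropanecarbaldehyde (C5 aldehyde on C6; chain C8–C9–C10(=O)–C14 on C7), via secondary ozonide 2 (not isolated)
Conditions: O3, CH2Cl2, −78 °C; Me2S, −78 °C → rt
Reagents that add atoms: ozone, [O-][O+]=O
Why: Ozonolysis with reductive work-up cleaves the only alkene (the later C5 and C10) and leaves the chiral-pool cyclopropane centres C6 and C7, which already have the configuration of the target, untouched.

**Step 2**
Reactants: 3 keto aldehyde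
Product: 5 cis-[2,2-dimethyl-3-(3-oxobutyl)cyclopropyl]acetaldehyde (new aldehyde carbon = C1), via enol ether 4 (not isolated)
Conditions: MeOCH2PPh3Cl, KHMDS, THF, −78 °C; 3, −78 → −20 °C; then 1 M HCl, THF, rt, short contact
Reagents that add atoms: (methoxymethyl)triphenylphosphonium chloride, COC[P+](c1ccccc1)(c1ccccc1)c1ccccc1.[Cl-]; water, O
Why: In this Wittig homologation the ylide should take the aldehyde far faster than the methyl ketone at low temperature, and hydrolysis of the enol ether protonates C5 and puts the cation on C1, so no cyclopropylcarbinyl cation arises.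

**Step 3**
Reactants: 5 homologated keto aldehyde
Product: 6 4,8,8-trimethylbicyclo[5.1.0]oct-3-ene (ring-enlarged carene, C1=C10 alkene, cis-fused cyclopropane)
Conditions: TiCl3(DME)1.5, Zn–Cu couple, DME, reflux; 5 added slowly by syringe pump (high dilution)
Reagents that add atoms: none
Why: Intramolecular McMurry coupling of a 7-oxo aldehyde is a standard entry to 1-methylcycloheptenes, and both ketyl carbons (C1, C10) are separated from the cyclopropane by CH2 groups, so the three-membered ring should not open.

**Step 4**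
Reactants: 6 bicyclic alkene
Product: 8 4,8,8-trimethylbicyclo[5.1.0]octan-3-ol (C1–OH α, H10 α, C14 β), via alkylborane 7 (not isolated)
Conditions: BH3·THF, THF, 0 °C → rt; then NaOH, 30% H2O2, 0 °C
Reagents that add atoms: hydrogen peroxide, OO
Why: Hydroboration–oxidation puts boron on the less substituted C1 and delivers H to C10 syn from the α face, opposite the C11 bridge whose endo methyl covers the β face (as in the carenes), which sets C10.

**Step 5**
Reactants: 8 alcohol
Product: 9 4,8,8-trimethylbicyclo[5.1.0]octan-3-one (C1 ketone, H10 α)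
Conditions: Pr4N[RuO4] (5 mol %), NMO, 4 Å MS, CH2Cl2, rt
Reagents that add atoms: none
Why: The Ley–Griffith oxidation is neutral and non-enolising, so C10, now α to the ketone, should keep its configuration.

**Step 6**
Reactants: 9 ketone
Product: 11 C1(OSiMe3)=C5 enol silane of 9, via lithium enolate 10 (not isolated)
Conditions: LDA, THF, −78 °C; TMSCl, −78 → 0 °C
Reagents that add atoms: chlorotrimethylsilane, C[Si](C)(C)Cl
Why: Kinetic deprotonation by the hindered amide takes the C5 methylene rather than the C10 methine, and O-silylation fixes this regiochemistry without touching C10.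

**Step 7**
Reactants: 12 3-nitrobutan-2-ol
Product: 14 2-nitrobut-2-ene, via mesylate 13 (not isolated)
Conditions: MsCl, Et3N (2.2 equiv), CH2Cl2, 0 °C
Reagents that add atoms: none
Why: Mesylation of a β-nitro alcohol followed by E1cB loss of mesylate is the usual nitroalkene preparation.

**Step 8**
Reactants: 11 enol silane; 14 2-nitrobut-2-ene
Product: 16 4,8,8-trimethyl-2-(3-oxobutan-2-yl)bicyclo[5.1.0]octan-3-one (1,4-diketone; side chain C4/C15/C3/C2 α on C5, H5 β), via silyl nitronate 15 (not isolated)
Conditions: SnCl4, CH2Cl2, −78 → 0 °C; then H2O, 40 °C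
Reagents that add atoms: water, O
Why: Lewis-acid Mukaiyama–Michael addition of an enol silane to a nitroalkene followed by Nef hydrolysis is an established 1,4-diketone synthesis, and C5 should react on its α face, anti to the C11 bridge on neighbouring C6, which sets C5.

**Step 9**
Reactants: 16 1,4-diketone
Product: 19 aromadendr-1-en-3-one (tricyclic enone; H5 β, H10 α), via lithium aldolate 17 (not isolated), via aldol acetate 18 (not isolated)
Conditions: LiHMDS (1.05 equiv), THF, −78 → −20 °C; Ac2O, −20 → 0 °C; DBU, rt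
Reagents that add atoms: none
Why: The base takes the only primary α-proton (C2 methyl), the terminal enolate closes on C1 in a 5-(enolexo)-exo-trig intramolecular aldol addition, and acetylation with E1cB elimination gives the C1=C2 enone without an equilibrating medium that could epimerise C10 or C5 or shift the alkene to C4=C5.

**Step 10**
Reactants: 20 benzaldehyde; 21 diallyl malonate
Product: 22 diallyl 2-benzylidenemalonate
Conditions: piperidine, AcOH (10 mol % each), toluene, reflux, Dean–Stark
Reagents that add atoms: none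
Why: This is a Knoevenagel condensation, and allyl esters are chosen so that the malonic acid can later be freed without hydroxide.

**Step 11**
Reactants: 19 tricyclic enone; 22 diallyl benzylidenemalonate
Product: 24 diallyl [phenyl(3-oxoaromadendr-1-en-4β-yl)methyl]malonate (C1′ β and C15 α on C4; C1′ as in the target), via lithium dienolate 23 (not isolated)
Conditions: LDA (1.05 equiv), THF, −78 °C; 22, −78 → −40 °C; AcOH/THF quench at −78 °C
Reagents that add atoms: none
Why: In this Michael addition of the kinetic cross-conjugated (α′) dienolate the acceptor should reach C4 on the β face, anti to the C5–C6 bond, and stack over the dienolate as in the formal Diels–Alder (double Michael) mode of such enolates, with lithium bridging O3 and the ester trans to phenyl and the phenyl turned outward toward H5, which sets C4 and C1′; the second Michael closure onto fully substituted C1 is too crowded to persist.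

**Step 12**
Reactants: 24 diallyl malonate adduct
Product: 25 [phenyl(3-oxoaromadendr-1-en-4β-yl)methyl]malonic acid
Conditions: Pd(PPh3)4 (5 mol %), morpholine (10 equiv), THF, rt; cold aq KHSO4
Reagents that add atoms: none
Why: Tsuji–Trost deallylation with zerovalent palladium and an amine allyl acceptor frees both acids at room temperature under near-neutral conditions, which avoids retro-Michael cleavage of the crowded C4–C1′ bond, γ-epimerisation of the enone and decarboxylation.

**Step 13**
Reactants: 25 malonic acid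
Product: 26 [phenyl(3-oxoaromadendr-1-en-4β-yl)methyl]malonyl dichloride
Conditions: (COCl)2 (3 equiv), DMF (cat.), CH2Cl2, 0 °C → rt; concentrated and used crude
Reagents that add atoms: oxalyl chloride, O=C(Cl)C(=O)Cl
Why: Vilsmeier-type activation with oxalyl chloride and catalytic DMF turns monosubstituted malonic acids into their dichlorides at or below room temperature and leaves the enone alone.

**Step 14**
Reactants: 26 malonyl dichloride; 27 dimethyl 3-oxopentanedioate
Product: 30 dimethyl 2,4,6-trihydroxy-5-[phenyl(3-oxoaromadendr-1-en-4β-yl)methyl]isophthalate, via chlorocarbonyl ketene 28 (not isolated), via open-chain acyl chloride 29 (not isolated)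
Conditions: 27 (1.2 equiv), MgCl2 (2.5 equiv), Et3N (5 equiv), MeCN/CH2Cl2, 0 °C; 26 in CH2Cl2 added slowly, −20 °C → rt; 1 M HCl work-up
Reagents that add atoms: none
Why: Et3N and MgCl2 turn 27 into its chelated magnesium enolate and strip HCl from 26 to give ketene 28, whose unhindered sp carbon is attacked by the enolate carbon (bond Ar1–Ar2) to give 29. The second active methylene of 29, again held as a magnesium chelate, attacks the remaining acyl chloride (or the acyl ketene derived from it) to form Ar5–Ar4, and the resulting cyclohexane-1,3,5-trione enolises at once to the hydrogen-bonded arene, which makes the sequence irreversible. The closest known reactions are the C-acylation of magnesium β-keto ester enolates by acid chlorides and the Claisen-type cyclocondensation of malonyl units with 3-oxoglutarates to phloroglucinol dicarboxylates. The single ring closed is the six-membered carbocycle, by a 6-(enolexo)-exo-trig Dieckmann-type attack. No stereocentre is formed, and C4 (quaternary), C1′, C5 and C10 carry no hydrogen that this weak base should remove. The selectivity needed is carbon over oxygen acylation in the closure, which the oxophilic magnesium secures by binding the enolate oxygens, while slow addition into excess enolate limits ketene oligomerisation; arene regiochemistry does not arise, because the two ortho hydroxyls and the two esters are equivalent.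

**Step 15**
Reactants: 30 phloroglucinol diester enone
Product: 32 bridged oxepane C3 alcohol (O on C1 β; two free phenols, two methyl esters), via bridged ketone 31 (not isolated)
Conditions: DBU (0.3 equiv), THF, 40 °C; then MeOH, CeCl3·7H2O, NaBH4, −40 °C
Reagents that add atoms: none
Why: In this intramolecular oxa-Michael addition a phenoxide ortho to C1′ can reach C1 only on the β face on which C1′ sits, so the tether sets C1, and because the addition is reversible the β-aryloxy ketone is reduced in the same flask under Luche-type conditions, after which E1cB reversal is impossible.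

**Step 16**
Reactants: 32 diphenol alcohol
Product: 33 bis(benzyl ether) of 32 (C3–OH free)
Conditions: BnBr (2.4 equiv), K2CO3, DMF, rt
Reagents that add atoms: benzyl bromide, BrCc1ccccc1
Why: In this Williamson etherification carbonate deprotonates only the two acidic phenols, so the hindered C3 alcohol stays free, and the benzyl ethers block quinone-methide formation in the later ester reduction.

**Step 17**
Reactants: 33 alcohol
Product: 35 O-(C3) S-methyl xanthate, via sodium xanthate 34 (not isolated)
Conditions: NaH, THF, 0 °C; CS2; MeI, rt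
Reagents that add atoms: carbon disulfide, S=C=S; iodomethane, CI
Why: Xanthate formation through the small electrophile CS2 works on hindered secondary alkoxides and leaves aryl esters and ethers alone.

**Step 18**
Reactants: 35 xanthate
Product: 36 C3-deoxy bridged oxepane diester bis(benzyl ether)
Conditions: Bu3SnH (5 equiv, about 0.5 M), Et3B (0.2 equiv), air, toluene, rt
Reagents that add atoms: none
Why: Barton–McCombie deoxygenation suits a neopentyl secondary alcohol where ionic displacement cannot work, and room-temperature initiation with a high stannane concentration is chosen so that hydrogen transfer to the C3 radical outruns β-scission of the C4–C1′ bond.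

**Step 19**
Reactants: 36 diester
Product: 37 bis(hydroxymethyl) compound
Conditions: LiAlH4, THF, 0 °C → rt
Reagents that add atoms: none
Why: Hydride reduction of both flanked aryl esters gives the benzylic alcohols, and with the phenols benzylated no ortho-quinone methide can form and be over-reduced to methyl.

**Step 20**
Reactants: 37 diol
Product: 38 dialdehyde bis(benzyl ether)
Conditions: Dess–Martin periodinane (2.5 equiv), CH2Cl2, rt
Reagents that add atoms: none
Why: Dess–Martin oxidation of primary benzylic alcohols stops at the aldehyde and is mild enough for the tertiary alkyl aryl ether and the cyclopropane.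

**Step 21**
Reactants: 38 dialdehyde bis(benzyl ether)
Product: 39 psiguadial A
Conditions: H2 (1 atm), Pd/C (10 wt %), EtOAc, rt
Reagents that add atoms: none
Why: Hydrogenolysis of aryl benzyl ethers is neutral, so the tertiary ether, the unactivated cyclopropane and the aldehydes (which become chelated, vinylogous-acid-like carbonyls as the phenols appear) should survive.

**Compound list**
1 | (+)-2-carene, (1S,6R)-3,7,7-trimethylbicyclo[4.1.0]hept-2-ene | CC1=C[C@H]2[C@@H](CC1)C2(C)C | starting material
2 | secondary ozonide of 1 | CC12CC[C@@H]3[C@H](C(OO1)O2)C3(C)C | intermediate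
3 | cis-2,2-dimethyl-3-(3-oxobutyl)cyclopropanecarbaldehyde | CC(=O)CC[C@@H]1[C@H](C=O)C1(C)C | intermediate
4 | methyl enol ether of the homologated aldehyde (E/Z) | CC(=O)CC[C@@H]1[C@H](C=COC)C1(C)C | intermediate
5 | cis-[2,2-dimethyl-3-(3-oxobutyl)cyclopropyl]acetaldehyde | CC(=O)CC[C@@H]1[C@H](CC=O)C1(C)C | intermediate
6 | 4,8,8-trimethylbicyclo[5.1.0]oct-3-ene | CC1=CC[C@H]2[C@@H](CC1)C2(C)C | intermediate
7 | C1 alkylborane (B α, H10 α) | C[C@H]1CC[C@@H]2[C@H](C[C@@H]1B)C2(C)C | intermediate
8 | 4,8,8-trimethylbicyclo[5.1.0]octan-3-ol (OH α, C14 β) | C[C@H]1CC[C@@H]2[C@H](C[C@@H]1O)C2(C)C | intermediate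
9 | 4,8,8-trimethylbicyclo[5.1.0]octan-3-one (H10 α) | C[C@H]1CC[C@@H]2[C@H](CC1=O)C2(C)C | intermediate
10 | lithium C1=C5 enolate of 9 | C[C@H]1CC[C@@H]2[C@H](C=C1[O-])C2(C)C.[Li+] | intermediate
11 | trimethylsilyl C1=C5 enol ether of 9 | C[C@H]1CC[C@@H]2[C@H](C=C1O[Si](C)(C)C)C2(C)C | intermediate
12 | 3-nitrobutan-2-ol | CC(O)C(C)[N+](=O)[O-] | starting material
13 | 3-nitrobutan-2-yl methanesulfonate | CC(OS(C)(=O)=O)C(C)[N+](=O)[O-] | intermediate
14 | 2-nitrobut-2-ene | CC=C(C)[N+](=O)[O-] | intermediate
15 | trimethylsilyl nitronate of the Michael adduct | C[C@H]1CC[C@@H]2[C@H]([C@H](C(C)C(C)=[N+]([O-])O[Si](C)(C)C)C1=O)C2(C)C | intermediate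
16 | 1,4-diketone (side chain α on C5, H5 β) | C[C@H]1CC[C@@H]2[C@H]([C@H](C(C)C(C)=O)C1=O)C2(C)C | intermediate
17 | lithium aldolate (C1–O, C1–C2 bond closed) | C[C@H]1CC[C@@H]2[C@H]([C@@H]3C(C)C(=O)CC31[O-])C2(C)C.[Li+] | intermediate
18 | tertiary aldol acetate | C[C@H]1CC[C@@H]2[C@H]([C@@H]3C(C)C(=O)CC31OC(C)=O)C2(C)C | intermediate
19 | aromadendr-1-en-3-one (H5 β, H10 α, C4 epimers) | C[C@H]1CC[C@@H]2[C@H]([C@@H]3C(C)C(=O)C=C31)C2(C)C | intermediate
20 | benzaldehyde | O=Cc1ccccc1 | starting material
21 | diallyl malonate | C=CCOC(=O)CC(=O)OCC=C | starting material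
22 | diallyl 2-benzylidenemalonate | C=CCOC(=O)C(=Cc1ccccc1)C(=O)OCC=C | intermediate
23 | lithium cross-conjugated dienolate of 19 | C[C@H]1CC[C@@H]2[C@H]([C@@H]3C(C)=C([O-])C=C31)C2(C)C.[Li+] | intermediate
24 | diallyl [phenyl(3-oxoaromadendr-1-en-4β-yl)methyl]malonate | C[C@H]1CC[C@@H]2[C@H]([C@@H]3[C@](C)(C(=O)C=C31)[C@@H](c1ccccc1)C(C(=O)OCC=C)C(=O)OCC=C)C2(C)C | intermediate
25 | [phenyl(3-oxoaromadendr-1-en-4β-yl)methyl]malonic acid | C[C@H]1CC[C@@H]2[C@H]([C@@H]3[C@](C)(C(=O)C=C31)[C@@H](c1ccccc1)C(C(=O)O)C(=O)O)C2(C)C | intermediate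
26 | [phenyl(3-oxoaromadendr-1-en-4β-yl)methyl]malonyl dichloride | C[C@H]1CC[C@@H]2[C@H]([C@@H]3[C@](C)(C(=O)C=C31)[C@@H](c1ccccc1)C(C(=O)Cl)C(=O)Cl)C2(C)C | intermediate
27 | dimethyl 3-oxopentanedioate | COC(=O)CC(=O)CC(=O)OC | starting material
28 | chlorocarbonyl ketene from 26 | C[C@H]1CC[C@@H]2[C@H]([C@@H]3[C@](C)(C(=O)C=C31)[C@@H](c1ccccc1)C(=C=O)C(=O)Cl)C2(C)C | intermediate
29 | open-chain mono-C-acylated 3-oxoglutarate acyl chloride | C[C@H]1CC[C@@H]2[C@H]([C@@H]3[C@](C)(C(=O)C=C31)[C@@H](c1ccccc1)C(C(=O)Cl)C(=O)C(C(=O)OC)C(=O)CC(=O)OC)C2(C)C | intermediate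
30 | dimethyl 2,4,6-trihydroxy-5-[phenyl(3-oxoaromadendr-1-en-4β-yl)methyl]isophthalate | C[C@H]1CC[C@@H]2[C@H]([C@@H]3[C@](C)(C(=O)C=C31)[C@@H](c1ccccc1)c1c(O)c(C(=O)OC)c(O)c(C(=O)OC)c1O)C2(C)C | intermediate
31 | bridged oxepane C3 ketone, diester diphenol | C[C@H]1CC[C@@H]2[C@H]([C@@H]3[C@]4(C)C(=O)C[C@@]31Oc1c(C(=O)OC)c(O)c(C(=O)OC)c(O)c1[C@@H]4c1ccccc1)C2(C)C | intermediate
32 | bridged oxepane C3 alcohol, diester diphenol | C[C@H]1CC[C@@H]2[C@H]([C@@H]3[C@]4(C)C(O)C[C@@]31Oc1c(C(=O)OC)c(O)c(C(=O)OC)c(O)c1[C@@H]4c1ccccc1)C2(C)C | intermediate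
33 | bis(benzyl ether) of 32 | C[C@H]1CC[C@@H]2[C@H]([C@@H]3[C@]4(C)C(O)C[C@@]31Oc1c(C(=O)OC)c(OCc5ccccc5)c(C(=O)OC)c(OCc5ccccc5)c1[C@@H]4c1ccccc1)C2(C)C | intermediate
34 | sodium O-(C3) xanthate | C[C@H]1CC[C@@H]2[C@H]([C@@H]3[C@]4(C)C(OC(=S)[S-])C[C@@]31Oc1c(C(=O)OC)c(OCc5ccccc5)c(C(=O)OC)c(OCc5ccccc5)c1[C@@H]4c1ccccc1)C2(C)C.[Na+] | intermediate
35 | O-(C3) S-methyl xanthate | C[C@H]1CC[C@@H]2[C@H]([C@@H]3[C@]4(C)C(OC(=S)SC)C[C@@]31Oc1c(C(=O)OC)c(OCc5ccccc5)c(C(=O)OC)c(OCc5ccccc5)c1[C@@H]4c1ccccc1)C2(C)C | intermediate
36 | C3-deoxy diester bis(benzyl ether) | C[C@H]1CC[C@@H]2[C@H]([C@@H]3[C@]4(C)CC[C@@]31Oc1c(C(=O)OC)c(OCc5ccccc5)c(C(=O)OC)c(OCc5ccccc5)c1[C@@H]4c1ccccc1)C2(C)C | intermediate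
37 | bis(hydroxymethyl) bis(benzyl ether) | C[C@H]1CC[C@@H]2[C@H]([C@@H]3[C@]4(C)CC[C@@]31Oc1c(CO)c(OCc5ccccc5)c(CO)c(OCc5ccccc5)c1[C@@H]4c1ccccc1)C2(C)C | intermediate
38 | dialdehyde bis(benzyl ether) | C[C@H]1CC[C@@H]2[C@H]([C@@H]3[C@]4(C)CC[C@@]31Oc1c(C=O)c(OCc5ccccc5)c(C=O)c(OCc5ccccc5)c1[C@@H]4c1ccccc1)C2(C)C | intermediate
39 | psiguadial A | C[C@H]1CC[C@@H]2[C@H]([C@@H]3[C@]4(C)CC[C@@]31Oc1c(C=O)c(O)c(C=O)c(O)c1[C@@H]4c1ccccc1)C2(C)C | target

**Step count**
Total steps: 21. Longest linear sequence: 19 steps (1 → 39 through steps 1–6, 8, 9 and 11–21). Steps 7 and 10 are side branches.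

**Steps most likely to fail**

1. **Step 14.** The ring closure may run through oxygen instead of carbon, or the hindered ketene may oligomerise before it meets the enolate.
   - Fallback route: 26 → F1 → 30.
   - Compounds 26 and 27 are heated in toluene without magnesium, so that C-acylation followed by O-acylation is accepted.
   - The product isolated is methyl 4-hydroxy-6-(2-methoxy-2-oxoethyl)-2-oxo-3-[phenyl(3-oxoaromadendr-1-en-4β-yl)methyl]-2H-pyran-5-carboxylate F1.
   - Mg(OMe)2 in MeOH at reflux then opens the lactone by methanolysis. The freed 3-oxoglutarate methylene closes on the new methyl ester in a Dieckmann reaction, which returns the material to 30.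

2. **Step 15.** The oxa-Michael equilibrium may lie on the open side, because the phenol is acidic and C1 is fully substituted; the hydride would then consume the enone.
   - Fallback route: 30 → F2 → 32.
   - Luche reduction (NaBH4, CeCl3·7H2O, MeOH, −40 °C) of the enone gives the C3 allylic alcohol F2.
   - An irreversible hydrogen-atom-transfer hydroalkoxylation follows. Reagents: [N,N′-bis(3,5-di-tert-butylsalicylidene)-1,2-cyclohexanediaminato]cobalt (divalent cobalt) as catalyst, N-fluoro-2,4,6-trimethylpyridinium triflate and PhSiH3 in toluene at rt.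
   - This places H on C2 and lets the ortho phenol capture C1 on the β face, giving 32.

3. **Step 11.** Facial selectivity at the benzylidene carbon may be poor, or the crowded adduct may revert by retro-Michael cleavage on warming.
   - Fallback route: 19 → F3 → F4 → F5 → 24. The roles at C1′ are exchanged.
   - The dienolate (LDA, −78 °C) is trapped on its β face with monomeric formaldehyde to give the 4β-hydroxymethyl ketone F3.
   - Dess–Martin oxidation gives the non-enolisable keto aldehyde F4.
   - Knoevenagel condensation with 21 (TiCl4, pyridine, THF, 0 °C) gives the alkylidenemalonate F5.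
   - Ph2CuLi (Et2O, −78 °C) adds to C1′ in preference to the β,β-disubstituted enone. Attack should occur anti to C5 in the conformer that eclipses C15 with the alkene, which leads to 24.

**Further compounds**
F1 | step 14 | methyl 4-hydroxy-6-(2-methoxy-2-oxoethyl)-2-oxo-3-[phenyl(3-oxoaromadendr-1-en-4β-yl)methyl]-2H-pyran-5-carboxylate | C[C@H]1CC[C@@H]2[C@H]([C@@H]3[C@](C)(C(=O)C=C31)[C@@H](c1ccccc1)C1=C(O)C(C(=O)OC)=C(CC(=O)OC)OC1=O)C2(C)C
F2 | step 15 | dimethyl 2,4,6-trihydroxy-5-[phenyl(3-hydroxyaromadendr-1-en-4β-yl)methyl]isophthalate | C[C@H]1CC[C@@H]2[C@H]([C@@H]3[C@](C)(C(O)C=C31)[C@@H](c1ccccc1)c1c(O)c(C(=O)OC)c(O)c(C(=O)OC)c1O)C2(C)C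
F3 | step 11 | 4β-(hydroxymethyl)aromadendr-1-en-3-one | C[C@H]1CC[C@@H]2[C@H]([C@@H]3[C@](C)(C(=O)C=C31)CO)C2(C)C
F4 | step 11 | 3-oxoaromadendr-1-ene-4β-carbaldehyde | C[C@H]1CC[C@@H]2[C@H]([C@@H]3[C@](C)(C(=O)C=C31)C=O)C2(C)C
F5 | step 11 | diallyl 2-[(3-oxoaromadendr-1-en-4β-yl)methylidene]malonate | C[C@H]1CC[C@@H]2[C@H]([C@@H]3[C@](C)(C(=O)C=C31)C=C(C(=O)OCC=C)C(=O)OCC=C)C2(C)C
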